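The flavanone pyranone ring is assembled as a flavone by a [3+3] union: the enolate of an aryl methyl ketone supplies O1–C2–C3 and 2,6-difluoro-4-methoxybenzoyl chloride supplies C4–C4a–C8a. C-acylation makes C3–C4, and the diketonate oxygen then displaces an ortho fluoride to make O1–C8a in the same flask. The step exploits ring A, where the acyl-bearing C4a is flanked by two oxygenated carbons (C5 and C8a): the two C–F bonds are equivalent, and the surviving fluoride becomes the C5 oxygen. The ketone precursor is 7,4'-di-O-benzylkaempferol arylated at O3 with 4'-fluoroacetophenone. Copper hydride conjugate reduction later sets C2 as S.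

Key step: step 4

Remark on the chemistry: in step 6 the ligand antipode that delivers hydride to the C2 face giving (2S) is meant; (S)-DTBM-SEGPHOS is written and the choice should be confirmed on 7-methoxyflavone before use, otherwise the (R)-ligand is taken.

Step 1
Reactants: 1 kaempferol
Product: 2 7-(benzyloxy)-2-[4-(benzyloxy)phenyl]-3,5-dihydroxy-4H-chromen-4-one (7,4'-di-O-benzylkaempferol)
Conditions: BnBr (2.1 equiv), K2CO3 (2.2 equiv), DMF, 0 °C → rt
Reagents that add atoms: benzyl bromide BrCc1ccccc1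
Why: Williamson etherification, in which the 7-OH and 4'-OH are the most acidic and least hindered hydroxyls whereas the 3-OH and especially the 5-OH are hydrogen-bonded to the C4 carbonyl, so two equivalents of benzyl bromide should go mainly to O7 and O4'.

Step 2
Reactants: 2 7,4'-di-O-benzylkaempferol; 3 4'-fluoroacetophenone
Product: 4 3-(4-acetylphenoxy)-7-(benzyloxy)-2-[4-(benzyloxy)phenyl]-5-hydroxy-4H-chromen-4-one
Conditions: 3 (1.5 equiv), K2CO3 (1.5 equiv), DMF, 110 °C, argon
Reagents that add atoms: none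
Why: SNAr diaryl ether formation, in which carbonate deprotonates the 3-OH (more acidic than the chelated 5-OH) and the flavonolate oxygen displaces the fluoride para to the acetyl group through a Meisenheimer intermediate.

Step 3
Reactants: 5 2,6-difluoro-4-methoxybenzoic acid
Product: 6 2,6-difluoro-4-methoxybenzoyl chloride
Conditions: (COCl)2 (1.5 equiv), DMF (cat.), CH2Cl2, 0 °C → rt; evaporate, use crude
Reagents that add atoms: oxalyl chloride ClC(=O)C(Cl)=O
Why: Acid chloride formation through the catalytic chloroiminium (Vilsmeier-type) species, driven by loss of gases and leaving the aryl fluorides and the methyl ether untouched.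

Step 4
Reactants: 4 3-(4-acetylphenoxy)-7-(benzyloxy)-2-[4-(benzyloxy)phenyl]-5-hydroxy-4H-chromen-4-one; 6 2,6-difluoro-4-methoxybenzoyl chloride
Product: 8 7-(benzyloxy)-2-[4-(benzyloxy)phenyl]-3-[4-(5-fluoro-7-methoxy-4-oxo-4H-chromen-2-yl)phenoxy]-5-hydroxy-4H-chromen-4-one, via 1,3-diketone 7 (not isolated)
Conditions: LiHMDS (3.2 equiv), THF, −78 °C; 6 (1.2 equiv), −78 → 0 °C; then DMF, K2CO3, 90 °C, one flask
Reagents that add atoms: none
Why: LiHMDS converts 4 into its lithium phenoxide/methyl ketone enolate, the enolate carbon attacks the acyl chloride (Claisen-type C-acylation, C3–C4 bond) and the third equivalent of base stores the product as diketonate 7; on heating in DMF the enolate oxygen on the C2 side adds to an ortho C–F carbon of the 2,6-difluoroaryl ketone and fluoride leaves (addition–elimination, O1–C8a bond). The closest known reaction type is the chromone synthesis from ketone enolates and 2-fluorobenzoyl chlorides, that is enolate acylation followed by intramolecular SNAr. The pyranone ring closes in a 6-exo-trig sense onto the arene carbon through a Meisenheimer intermediate activated by the ortho carbonyl. No stereocentre is formed here; C2 stays sp2 and is set in step 6. The step needs C- over O-acylation and ring closure over intermolecular substitution: the lithium enolate with excess base favours the diketonate, the chelated 5-phenoxide is a poor acyl acceptor, the two C–F positions are equivalent so regiochemistry is moot, and no external nucleophile is present.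

Step 5
Reactants: 8 5-fluoro-7-methoxyflavone-containing biflavone ether
Product: 9 7-(benzyloxy)-3-{4-[5-(benzyloxy)-7-methoxy-4-oxo-4H-chromen-2-yl]phenoxy}-2-[4-(benzyloxy)phenyl]-5-hydroxy-4H-chromen-4-one
Conditions: BnOH (1.5 equiv), NaH (2.6 equiv), THF/DMF, 0 °C → rt; aq NH4Cl
Reagents that add atoms: benzyl alcohol OCc1ccccc1
Why: SNAr, in which the C5 fluoride is ortho to the ring-fusion carbon bearing the C4 carbonyl and has no donor ortho or para to it, so sodium benzyl oxide should displace it at or below room temperature while the fluorine-free flavonol unit and its chelated phenoxide stay unchanged.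

Step 6
Reactants: 9 5-benzyloxy-7-methoxyflavone-containing biflavone ether
Product: 10 7-(benzyloxy)-3-{4-[(2S)-5-(benzyloxy)-7-methoxy-4-oxochroman-2-yl]phenoxy}-2-[4-(benzyloxy)phenyl]-5-hydroxy-4H-chromen-4-one
Conditions: Cu(OAc)2·H2O (5 mol %), (S)-DTBM-SEGPHOS (5.5 mol %), (EtO)2MeSiH (4 equiv), t-BuOH (2 equiv), toluene/THF, 0 °C → rt; aq NH4Cl
Reagents that add atoms: none
Why: Copper hydride-catalysed asymmetric 1,4-reduction of a chromone, in which the chiral bisphosphine–CuH adds hydride to C2 of the trisubstituted enone from the face dictated by the ligand to set C2 as S, the copper enolate is protonated by t-BuOH, and the tetrasubstituted 3-aryloxychromone of the other unit is too hindered to react (excess silane covers the free phenol).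

Step 7
Reactants: 10 tri-O-benzyl (2S)-flavanone–flavonol ether
Product: 11 3-{4-[(2S)-5-hydroxy-7-methoxy-4-oxochroman-2-yl]phenoxy}-5,7-dihydroxy-2-(4-hydroxyphenyl)-4H-chromen-4-one (target)
Conditions: H2 (1 atm), 10% Pd/C, EtOAc/MeOH, rt
Reagents that add atoms: none
Why: Hydrogenolysis of the three benzyl aryl ethers under neutral conditions, which should neither open the base-sensitive flavanone ring nor touch C2, so the S configuration is kept.

Compound list
1 | kaempferol, 3,5,7-trihydroxy-2-(4-hydroxyphenyl)-4H-chromen-4-one | O=c1c(O)c(-c2ccc(O)cc2)oc2cc(O)cc(O)c12 | starting material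
2 | 7-(benzyloxy)-2-[4-(benzyloxy)phenyl]-3,5-dihydroxy-4H-chromen-4-one | O=c1c(O)c(-c2ccc(OCc3ccccc3)cc2)oc2cc(OCc3ccccc3)cc(O)c12 | intermediate
3 | 4'-fluoroacetophenone, 1-(4-fluorophenyl)ethanone | CC(=O)c1ccc(F)cc1 | starting material
4 | 3-(4-acetylphenoxy)-7-(benzyloxy)-2-[4-(benzyloxy)phenyl]-5-hydroxy-4H-chromen-4-one | CC(=O)c1ccc(Oc2c(-c3ccc(OCc4ccccc4)cc3)oc3cc(OCc4ccccc4)cc(O)c3c2=O)cc1 | intermediate
5 | 2,6-difluoro-4-methoxybenzoic acid | COc1cc(F)c(C(=O)O)c(F)c1 | starting material
6 | 2,6-difluoro-4-methoxybenzoyl chloride | COc1cc(F)c(C(Cl)=O)c(F)c1 | intermediate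
7 | 1-(2,6-difluoro-4-methoxyphenyl)-3-[4-({7-(benzyloxy)-2-[4-(benzyloxy)phenyl]-5-hydroxy-4-oxo-4H-chromen-3-yl}oxy)phenyl]propane-1,3-dione, present as its lithium enolate | COc1cc(F)c(C(=O)CC(=O)c2ccc(Oc3c(-c4ccc(OCc5ccccc5)cc4)oc4cc(OCc5ccccc5)cc(O)c4c3=O)cc2)c(F)c1 | intermediate (not isolated)
8 | 7-(benzyloxy)-2-[4-(benzyloxy)phenyl]-3-[4-(5-fluoro-7-methoxy-4-oxo-4H-chromen-2-yl)phenoxy]-5-hydroxy-4H-chromen-4-one | COc1cc(F)c2c(c1)oc(-c1ccc(Oc3c(-c4ccc(OCc5ccccc5)cc4)oc4cc(OCc5ccccc5)cc(O)c4c3=O)cc1)cc2=O | intermediate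
9 | 7-(benzyloxy)-3-{4-[5-(benzyloxy)-7-methoxy-4-oxo-4H-chromen-2-yl]phenoxy}-2-[4-(benzyloxy)phenyl]-5-hydroxy-4H-chromen-4-one | COc1cc(OCc2ccccc2)c2c(c1)oc(-c1ccc(Oc3c(-c4ccc(OCc5ccccc5)cc4)oc4cc(OCc5ccccc5)cc(O)c4c3=O)cc1)cc2=O | intermediate
10 | 7-(benzyloxy)-3-{4-[(2S)-5-(benzyloxy)-7-methoxy-4-oxochroman-2-yl]phenoxy}-2-[4-(benzyloxy)phenyl]-5-hydroxy-4H-chromen-4-one | COc1cc(OCc2ccccc2)c2c(c1)O[C@H](c1ccc(Oc3c(-c4ccc(OCc5ccccc5)cc4)oc4cc(OCc5ccccc5)cc(O)c4c3=O)cc1)CC2=O | intermediate
11 | 3-{4-[(2S)-5-hydroxy-7-methoxy-4-oxochroman-2-yl]phenoxy}-5,7-dihydroxy-2-(4-hydroxyphenyl)-4H-chromen-4-one | COc1cc(O)c2c(c1)O[C@H](c1ccc(Oc3c(-c4ccc(O)cc4)oc4cc(O)cc(O)c4c3=O)cc1)CC2=O | target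

Total step count: 7. Longest linear sequence: 6 steps (steps 1, 2, 4, 5, 6 and 7 from kaempferol); step 3 is a one-step side branch.

Steps most likely to fail

1. Step 6. Facial discrimination in the hydride transfer may be poor on this large substrate. The C4 carbonyl may also be over-reduced, or the copper enolate may open by loss of the ring phenoxide and re-close without stereocontrol. Fallback: setting out from 9, asymmetric hydrogenation with H2 (high pressure) over a chiral ruthenium N-heterocyclic carbene catalyst made from Ru(cod)(2-methylallyl)2, a chiral imidazolinium salt and KOt-Bu in toluene should reduce the C2=C3 bond and the ketone to the cis alcohol 7-(benzyloxy)-3-{4-[(2S,4S)-5-(benzyloxy)-4-hydroxy-7-methoxychroman-2-yl]phenoxy}-2-[4-(benzyloxy)phenyl]-5-hydroxy-4H-chromen-4-one F1. Oxidation of the benzylic carbinol with Dess–Martin periodinane (NaHCO3, CH2Cl2) then comes back to the route at 10.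

2. Step 4. O-acylation of the enolate or of the chelated phenoxide may compete with C-acylation, and the diketonate may undergo retro-Claisen cleavage before it closes. Fallback: setting out from 2, SNAr with 4-fluorobenzaldehyde (K2CO3, DMF) should give 4-({7-(benzyloxy)-2-[4-(benzyloxy)phenyl]-5-hydroxy-4-oxo-4H-chromen-3-yl}oxy)benzaldehyde F2. Monobenzylation of commercial 2',6'-dihydroxy-4'-methoxyacetophenone (BnBr, K2CO3, acetone) gives 1-[2-(benzyloxy)-6-hydroxy-4-methoxyphenyl]ethanone F3. Claisen–Schmidt condensation of the two (KOH, EtOH/THF) gives (E)-1-[2-(benzyloxy)-6-hydroxy-4-methoxyphenyl]-3-[4-({7-(benzyloxy)-2-[4-(benzyloxy)phenyl]-5-hydroxy-4-oxo-4H-chromen-3-yl}oxy)phenyl]prop-2-en-1-one F4. Oxidative cyclisation with catalytic I2 in DMSO at 120 °C closes the pyranone through O1–C2 and comes back to the route at 9.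

3. Step 2. The hindered, chelated flavonolate may attack the only moderately activated aryl fluoride slowly, which leaves time for thermal or oxidative degradation and for arylation at O5. Fallback: setting out from 2, Chan–Lam coupling with 4-acetylphenylboronic acid (Cu(OAc)2, pyridine, 4 Å molecular sieves, CH2Cl2, dry air, rt) forms the same aryl ether oxidatively at room temperature and comes back to the route at 4; it makes no new compound (F0).

Further compounds
F1 | step 6 | 7-(benzyloxy)-3-{4-[(2S,4S)-5-(benzyloxy)-4-hydroxy-7-methoxychroman-2-yl]phenoxy}-2-[4-(benzyloxy)phenyl]-5-hydroxy-4H-chromen-4-one | COc1cc(OCc2ccccc2)c2c(c1)O[C@H](c1ccc(Oc3c(-c4ccc(OCc5ccccc5)cc4)oc4cc(OCc5ccccc5)cc(O)c4c3=O)cc1)C[C@@H]2O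
F2 | step 4 | 4-({7-(benzyloxy)-2-[4-(benzyloxy)phenyl]-5-hydroxy-4-oxo-4H-chromen-3-yl}oxy)benzaldehyde | O=Cc1ccc(Oc2c(-c3ccc(OCc4ccccc4)cc3)oc3cc(OCc4ccccc4)cc(O)c3c2=O)cc1
F3 | step 4 | 1-[2-(benzyloxy)-6-hydroxy-4-methoxyphenyl]ethanone | CC(=O)c1c(O)cc(OC)cc1OCc1ccccc1
F4 | step 4 | (E)-1-[2-(benzyloxy)-6-hydroxy-4-methoxyphenyl]-3-[4-({7-(benzyloxy)-2-[4-(benzyloxy)phenyl]-5-hydroxy-4-oxo-4H-chromen-3-yl}oxy)phenyl]prop-2-en-1-one | COc1cc(O)c(C(=O)/C=C/c2ccc(Oc3c(-c4ccc(OCc5ccccc5)cc4)oc4cc(OCc5ccccc5)cc(O)c4c3=O)cc2)c(OCc2ccccc2)c1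
F0 | step 2 | none | none
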